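**Retrosynthetic overview**
- The target is (2R,3S)-naringenin joined through C3 to C8 of apigenin 7-O-sulfate. The sulfate is placed late on the only free phenol (flavone O7, carried as a methoxymethyl ether); all other phenols are benzyl ethers removed in the last step, and the C4 ketone comes from C4–H oxidation of a flavan.
- The strategy rests on ring C of the flavanone unit: the O1–C2 and C3–C4 bonds flank the trans C2–C3 unit (4-hydroxyphenyl on C2, flavon-8-yl on C3). Cutting both bonds gives an E-stilbene and the o-quinone methide of ring A, with C4 as its methylene carbon and O1 as its oxygen.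
- The stilbene comes from a Heck coupling of an 8-iodo-5,4'-di-O-benzyl-7-O-MOM-apigenin with 4-acetoxystyrene; the methide comes from 3,5-bis(benzyloxy)-2-(hydroxymethyl)phenol.
- Ring order: ring A, the 4-hydroxyphenyl ring and all three flavone rings are bought in; ring C is the only ring formed, by the oxa-[4+2] cycloaddition.

Key step: step 9

Assumption 1: the facial sense of the chiral phosphoric acid cannot be assigned with certainty in advance; the (R)-acid is written as the one giving the (2R,3S)-chroman, and the equally available (S)-acid is used if a first run shows the opposite sense.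
Assumption 2: the target is taken as the hydrogen sulfate (free acid) as drawn; the sulfate is carried as its sodium salt and protonated in the last operation, the acid being kept cold because aryl hydrogen sulfates hydrolyse when acidic solutions are concentrated.
Locants: plain locants (O1, C2, C3, C4, O5, O7, 4'-O) refer to the flavanone (earlier chroman) unit; locants marked "flavone" refer to the apigenin-derived unit.

**Route**

Step 1
Reactants: 1 2,4,6-trihydroxybenzaldehyde
Product: 2 4,6-bis(benzyloxy)-2-hydroxybenzaldehyde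
Conditions: BnBr (2.05 equiv), K2CO3, DMF, 0 °C → rt
Reagents that add atoms: benzyl bromide, BrCc1ccccc1
Why: Williamson etherification takes the para hydroxyl and one ortho hydroxyl, while the remaining ortho hydroxyl, hydrogen-bonded to the aldehyde, is the least reactive and is left free when benzyl bromide is limiting.

Step 2
Reactants: 2 4,6-bis(benzyloxy)-2-hydroxybenzaldehyde
Product: 3 3,5-bis(benzyloxy)-2-(hydroxymethyl)phenol
Conditions: NaBH4, THF/MeOH, 0 °C; pH 7 work-up, no acidic silica, used at once
Reagents that add atoms: none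
Why: borohydride reduction of the aldehyde leaves the benzyl ethers untouched, and the acid-free work-up is needed because this electron-rich salicyl alcohol ionises very easily.

Step 3
Reactants: 4 apigenin
Product: 5 apigenin 5,7,4'-triacetate
Conditions: Ac2O, pyridine, DMAP (cat.), rt
Reagents that add atoms: acetic anhydride, CC(=O)OC(C)=O
Why: exhaustive O-acylation under nucleophilic catalysis, DMAP being needed for the chelated 5-hydroxyl.

Step 4
Reactants: 5 apigenin 5,7,4'-triacetate
Product: 6 5,4'-di-O-acetylapigenin (free 7-hydroxyl)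
Conditions: PhSH, imidazole, NMP, 0 °C → rt
Reagents that add atoms: none
Why: thiolate-mediated transacylation is the known regioselective 7-O-deacylation of peracylated flavones, the 7-O-acetate being cleaved first because the 7-phenoxide, para to the pyranone carbonyl, is the best leaving group.

Step 5
Reactants: 6 5,4'-di-O-acetylapigenin
Product: 7 5,4'-di-O-acetyl-7-O-(methoxymethyl)apigenin
Conditions: MOMCl, i-Pr2NEt, CH2Cl2, 0 °C → rt
Reagents that add atoms: chloromethyl methyl ether, COCCl
Why: O-alkylation of the single free phenol with the chloromethyl ether under a hindered amine base, which leaves the two aryl acetates in place.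

Step 6
Reactants: 7 5,4'-di-O-acetyl-7-O-(methoxymethyl)apigenin
Product: 9 5,4'-di-O-benzyl-7-O-(methoxymethyl)apigenin, via 7-O-(methoxymethyl)apigenin 8 (not isolated)
Conditions: K2CO3, MeOH/THF, rt; evaporate; BnBr, K2CO3, DMF, 70 °C
Reagents that add atoms: benzyl bromide, BrCc1ccccc1
Why: base-catalysed methanolysis of the aryl acetates followed by Williamson etherification, with heating in DMF to benzylate the chelated 5-hydroxyl, while the MOM acetal is stable to base.

Step 7
Reactants: 9 5,4'-di-O-benzyl-7-O-(methoxymethyl)apigenin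
Product: 10 5-benzyloxy-2-(4-benzyloxyphenyl)-8-iodo-7-(methoxymethoxy)chromen-4-one
Conditions: NIS (1.1 equiv), CF3CO2H (10 mol %), MeCN, 0 °C → rt, dark
Reagents that add atoms: N-iodosuccinimide, O=C1CCC(=O)N1I
Why: electrophilic aromatic iodination of a fully O-alkylated 5,7-dioxygenated flavone goes to C8 (ortho to O7, para to O5) and not to C6, which lies between two alkoxy groups, and the acid is kept catalytic to spare the MOM ether.

Step 8
Reactants: 10 5-benzyloxy-2-(4-benzyloxyphenyl)-8-iodo-7-(methoxymethoxy)chromen-4-one; 11 4-acetoxystyrene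
Product: 13 (E)-5-benzyloxy-2-(4-benzyloxyphenyl)-8-[2-(4-hydroxyphenyl)ethenyl]-7-(methoxymethoxy)chromen-4-one, via 4-acetoxystyryl flavone 12 (not isolated)
Conditions: Pd(OAc)2 (5 mol %), P(o-tol)3, Et3N, DMF, 100 °C; then K2CO3, MeOH, rt
Reagents that add atoms: none
Why: Heck reaction (oxidative addition of the aryl iodide to zerovalent palladium, syn-carbopalladation of the styrene, syn β-hydride elimination) gives the E-stilbene, and methanolysis of the aryl acetate then frees the 4-hydroxyl needed in step 9.

Step 9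
Reactants: 13 (E)-5-benzyloxy-2-(4-benzyloxyphenyl)-8-[2-(4-hydroxyphenyl)ethenyl]-7-(methoxymethoxy)chromen-4-one; 3 3,5-bis(benzyloxy)-2-(hydroxymethyl)phenol
Product: 15 (2R,3S)-5,7-bis(benzyloxy)-2-(4-hydroxyphenyl)-3-[5-benzyloxy-2-(4-benzyloxyphenyl)-7-(methoxymethoxy)-4-oxochromen-8-yl]chroman (2,3-trans), via o-quinone methide 14 (not isolated)
Conditions: (R)-TRIP [(R)-3,3'-bis(2,4,6-triisopropylphenyl)-1,1'-binaphthyl-2,2'-diyl hydrogen phosphate] (10 mol %), 4 Å MS, CH2Cl2, 0 °C → rt, 3 (1.5 equiv) added over several hours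
Reagents that add atoms: none
Why: The phosphoric acid protonates the benzylic hydroxyl of 3 and, helped by the ring oxygens ortho and para to that carbon, expels water to give o-quinone methide 14 held on the phosphate, which also hydrogen-bonds the free 4-hydroxyl of 13; the stilbene carbon bearing the flavonyl group then attacks the methide CH2 (C3–C4 bond) while positive charge builds at the p-hydroxybenzylic carbon, which is captured by the methide oxygen (O1–C2 bond) in an asynchronous inverse-demand oxa-[4+2] cycloaddition. The closest known reaction type is the chiral-phosphoric-acid-catalysed oxa-Diels–Alder reaction of o-quinone methides, generated in situ from o-hydroxybenzyl alcohols, with hydroxystyrenes and other electron-rich aryl alkenes, applied here to a 1,2-diaryl alkene and a methide unsubstituted at its exocyclic carbon. Ring C is closed by the intermolecular cycloaddition itself, the second bond forming as a six-membered closure of the methide oxygen onto the quinone-methide-like benzylic carbon. C2 and C3 are set together: their trans relationship follows from suprafacial addition to the E-alkene, and their absolute sense (2R,3S) from the stilbene face that the phosphate-bound methide can reach inside the chiral pocket. The step needs regioselectivity (4-hydroxyphenyl on C2, flavonyl on C3), which the phosphate-bound free phenol secures as the strongest donor on the alkene while the oxygens of the flavone benzo ring are drawn into conjugation with the pyranone carbonyl, and it needs cycloaddition to outrun self-condensation of 14, which slow addition of 3 keeps low.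

Step 10
Reactants: 15 (2R,3S)-5,7-bis(benzyloxy)-2-(4-hydroxyphenyl)-3-(flavon-8-yl)chroman
Product: 16 (2R,3S)-5,7-bis(benzyloxy)-2-(4-benzyloxyphenyl)-3-[5-benzyloxy-2-(4-benzyloxyphenyl)-7-(methoxymethoxy)-4-oxochromen-8-yl]chroman
Conditions: BnBr, K2CO3, DMF, rt
Reagents that add atoms: benzyl bromide, BrCc1ccccc1
Why: Williamson etherification of the only free phenol, required because a free p-hydroxyphenyl group at C2 would be oxidised by DDQ to a p-quinone methide with opening of ring C.

Step 11
Reactants: 16 (2R,3S)-penta-O-benzyl-7-O-MOM chroman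
Product: 17 (2R,3R)-5,7-bis(benzyloxy)-2-(4-benzyloxyphenyl)-3-[5-benzyloxy-2-(4-benzyloxyphenyl)-7-(methoxymethoxy)-4-oxochromen-8-yl]chroman-4-ol (C4 epimers; C2/C3 arrangement unchanged, the C3 label changes only by priority)
Conditions: DDQ (1.3 equiv), CH2Cl2/H2O (10:1), 0 °C → rt
Reagents that add atoms: water, O
Why: DDQ benzylic C–H oxidation removes hydride from C4 because the resulting cation is stabilised by O5, O7 and O1 of ring A, as in the C4 functionalisation of benzylated flavan-3-ols, and water traps it; the new C4 centre, expected mainly anti to the C3 aryl group, is destroyed in step 12.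

Step 12
Reactants: 17 chroman-4-ol (C4 epimers)
Product: 18 (2R,3S)-5,7-bis(benzyloxy)-2-(4-benzyloxyphenyl)-3-[5-benzyloxy-2-(4-benzyloxyphenyl)-7-(methoxymethoxy)-4-oxochromen-8-yl]chroman-4-one
Conditions: Dess–Martin periodinane, CH2Cl2, 0 °C → rt
Reagents that add atoms: none
Why: Dess–Martin oxidation of the secondary benzylic alcohol under near-neutral conditions gives the flavanone, and C3, now α to the ketone, can only relax to the trans diequatorial arrangement already present.

Step 13
Reactants: 18 (2R,3S)-flavanone with flavone 7-O-MOM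
Product: 19 (2R,3S)-5,7-bis(benzyloxy)-2-(4-benzyloxyphenyl)-3-[5-benzyloxy-2-(4-benzyloxyphenyl)-7-hydroxy-4-oxochromen-8-yl]chroman-4-one
Conditions: HCl (3 M aq.), MeOH/THF, 45 °C
Reagents that add atoms: none
Why: acid-catalysed acetal exchange with methanol removes the MOM group, while aryl benzyl ethers and the flavanone ring, which acid does not open, persist.

Step 14
Reactants: 19 (2R,3S)-flavanone with free flavone 7-hydroxyl
Product: 20 sodium (2R,3S)-8-[5,7-bis(benzyloxy)-2-(4-benzyloxyphenyl)-4-oxochroman-3-yl]-5-benzyloxy-2-(4-benzyloxyphenyl)-4-oxochromen-7-yl sulfate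
Conditions: SO3·pyridine (5 equiv), pyridine, rt → 40 °C; aq. NaHCO3
Reagents that add atoms: sulfur trioxide–pyridine complex, O=S(=O)([O-])[n+]1ccccc1; sodium hydrogen carbonate, [Na+].OC([O-])=O
Why: O-sulfonation (sulfation) of the only free phenol by the sulfur trioxide–amine complex, the acidic carbonyl-conjugated flavone 7-hydroxyl reacting under conditions in which pyridine does not open ring C by β-elimination.

Step 15
Reactants: 20 sodium aryl sulfate, penta-O-benzyl
Product: 21 target, (2R,3S)-naringenin-(3→8)-apigenin 7-O-(hydrogen sulfate)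
Conditions: H2 (1 atm), Pd/C (10 wt %), THF/MeOH, rt; filter; HCl (1.0 equiv), 0 °C; C18, H2O/MeCN (0.1% HCO2H), cold
Reagents that add atoms: none
Why: catalytic hydrogenolysis cleaves the five aryl benzyl ethers under neutral conditions that aryl sulfate salts tolerate, the reaction being stopped at the calculated uptake to spare the flavone C2=C3 bond and the benzylic C2–O1 bond, and one equivalent of acid then protonates the sulfate.

**Compound list**
1 | 2,4,6-trihydroxybenzaldehyde | O=Cc1c(O)cc(O)cc1O | starting material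
2 | 4,6-bis(benzyloxy)-2-hydroxybenzaldehyde | O=Cc1c(O)cc(OCc2ccccc2)cc1OCc1ccccc1 | intermediate
3 | 3,5-bis(benzyloxy)-2-(hydroxymethyl)phenol | OCc1c(O)cc(OCc2ccccc2)cc1OCc1ccccc1 | intermediate
4 | apigenin | O=c1cc(-c2ccc(O)cc2)oc2cc(O)cc(O)c12 | starting material
5 | apigenin 5,7,4'-triacetate | O=c1cc(-c2ccc(OC(C)=O)cc2)oc2cc(OC(C)=O)cc(OC(C)=O)c12 | intermediate
6 | 5,4'-di-O-acetylapigenin | O=c1cc(-c2ccc(OC(C)=O)cc2)oc2cc(O)cc(OC(C)=O)c12 | intermediate
7 | 5,4'-di-O-acetyl-7-O-(methoxymethyl)apigenin | O=c1cc(-c2ccc(OC(C)=O)cc2)oc2cc(OCOC)cc(OC(C)=O)c12 | intermediate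
8 | 7-O-(methoxymethyl)apigenin (not isolated) | O=c1cc(-c2ccc(O)cc2)oc2cc(OCOC)cc(O)c12 | intermediate
9 | 5,4'-di-O-benzyl-7-O-(methoxymethyl)apigenin | O=c1cc(-c2ccc(OCc3ccccc3)cc2)oc2cc(OCOC)cc(OCc3ccccc3)c12 | intermediate
10 | 5-benzyloxy-2-(4-benzyloxyphenyl)-8-iodo-7-(methoxymethoxy)chromen-4-one | O=c1cc(-c2ccc(OCc3ccccc3)cc2)oc2c(I)c(OCOC)cc(OCc3ccccc3)c12 | intermediate
11 | 4-acetoxystyrene | CC(=O)Oc1ccc(C=C)cc1 | starting material
12 | (E)-8-(4-acetoxystyryl)-5-benzyloxy-2-(4-benzyloxyphenyl)-7-(methoxymethoxy)chromen-4-one (not isolated) | O=c1cc(-c2ccc(OCc3ccccc3)cc2)oc2c(/C=C/c3ccc(OC(C)=O)cc3)c(OCOC)cc(OCc3ccccc3)c12 | intermediate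
13 | (E)-5-benzyloxy-2-(4-benzyloxyphenyl)-8-(4-hydroxystyryl)-7-(methoxymethoxy)chromen-4-one | O=c1cc(-c2ccc(OCc3ccccc3)cc2)oc2c(/C=C/c3ccc(O)cc3)c(OCOC)cc(OCc3ccccc3)c12 | intermediate
14 | 3,5-bis(benzyloxy)-6-methylidenecyclohexa-2,4-dien-1-one, o-quinone methide (not isolated) | C=C1C(=O)C=C(OCc2ccccc2)C=C1OCc1ccccc1 | intermediate
15 | (2R,3S)-5,7-bis(benzyloxy)-2-(4-hydroxyphenyl)-3-[5-benzyloxy-2-(4-benzyloxyphenyl)-7-(methoxymethoxy)-4-oxochromen-8-yl]chroman | C1c2c(OCc3ccccc3)cc(OCc3ccccc3)cc2O[C@@H](c2ccc(O)cc2)[C@@H]1c1c(OCOC)cc(OCc2ccccc2)c2c(=O)cc(-c3ccc(OCc4ccccc4)cc3)oc12 | intermediate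
16 | (2R,3S)-5,7-bis(benzyloxy)-2-(4-benzyloxyphenyl)-3-[5-benzyloxy-2-(4-benzyloxyphenyl)-7-(methoxymethoxy)-4-oxochromen-8-yl]chroman | C1c2c(OCc3ccccc3)cc(OCc3ccccc3)cc2O[C@@H](c2ccc(OCc3ccccc3)cc2)[C@@H]1c1c(OCOC)cc(OCc2ccccc2)c2c(=O)cc(-c3ccc(OCc4ccccc4)cc3)oc12 | intermediate
17 | (2R,3R)-chroman-4-ol of 16, C4 epimers | OC1c2c(OCc3ccccc3)cc(OCc3ccccc3)cc2O[C@@H](c2ccc(OCc3ccccc3)cc2)[C@@H]1c1c(OCOC)cc(OCc2ccccc2)c2c(=O)cc(-c3ccc(OCc4ccccc4)cc3)oc12 | intermediate
18 | (2R,3S)-5,7-bis(benzyloxy)-2-(4-benzyloxyphenyl)-3-[5-benzyloxy-2-(4-benzyloxyphenyl)-7-(methoxymethoxy)-4-oxochromen-8-yl]chroman-4-one | O=C1c2c(OCc3ccccc3)cc(OCc3ccccc3)cc2O[C@@H](c2ccc(OCc3ccccc3)cc2)[C@@H]1c1c(OCOC)cc(OCc2ccccc2)c2c(=O)cc(-c3ccc(OCc4ccccc4)cc3)oc12 | intermediate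
19 | (2R,3S)-5,7-bis(benzyloxy)-2-(4-benzyloxyphenyl)-3-[5-benzyloxy-2-(4-benzyloxyphenyl)-7-hydroxy-4-oxochromen-8-yl]chroman-4-one | O=C1c2c(OCc3ccccc3)cc(OCc3ccccc3)cc2O[C@@H](c2ccc(OCc3ccccc3)cc2)[C@@H]1c1c(O)cc(OCc2ccccc2)c2c(=O)cc(-c3ccc(OCc4ccccc4)cc3)oc12 | intermediate
20 | sodium salt of the flavone 7-O-sulfate of 19 | [Na+].O=C1c2c(OCc3ccccc3)cc(OCc3ccccc3)cc2O[C@@H](c2ccc(OCc3ccccc3)cc2)[C@@H]1c1c(OS(=O)(=O)[O-])cc(OCc2ccccc2)c2c(=O)cc(-c3ccc(OCc4ccccc4)cc3)oc12 | intermediate
21 | (2R,3S)-5,7-dihydroxy-2-(4-hydroxyphenyl)-3-[5-hydroxy-2-(4-hydroxyphenyl)-4-oxo-7-(sulfooxy)chromen-8-yl]chroman-4-one, CNP0271389.1 | O=C1c2c(O)cc(O)cc2O[C@@H](c2ccc(O)cc2)[C@@H]1c1c(OS(=O)(=O)O)cc(O)c2c(=O)cc(-c3ccc(O)cc3)oc12 | target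

**Step count**
Total: 15 steps (steps 6 and 8 are two-stage, one-flask operations). Longest linear sequence: 13 steps, from apigenin 4 through steps 3–15 to 21.

**Steps most likely to fail**

1. Step 9. Three things may go wrong:
   - the very electron-rich methide may condense with itself or alkylate aromatic positions faster than it adds to the stilbene;
   - the flavone benzo ring may act as the controlling donor and reverse the regiochemistry;
   - the phosphate may discriminate the stilbene faces poorly, because the phenol sits far from the reacting carbons.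

   Fallback, setting out from 3 and 13 and returning at 15: the methide is generated thermally without acid (toluene, 110 °C, sealed vessel), the known thermal route from 2-hydroxybenzyl alcohols to flavans. This should give the racemic trans-chroman, that is 15 together with its enantiomer, the (2S,3R)-chroman F1. The two are separated by preparative chromatography on a polysaccharide chiral stationary phase (supercritical CO2/MeOH), and 15 re-enters at step 10.

2. Step 11. The C4 cation may lose the C3 proton to give a flav-3-ene, which is then over-oxidised, or hydride abstraction may occur at C2, before water from the second phase traps the cation.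

   Fallback, setting out from 16 and returning at 18: DDQ oxidation in CH2Cl2/MeOH, with methanol in large excess in one phase, should give the 4-methoxyflavan F2 (C4 epimers). A second DDQ oxidation in CH2Cl2/pH 7 buffer, an oxidative cleavage of the benzylic methyl ether, gives ketone 18 directly and bypasses 17 and step 12.

3. Step 15. Slow removal of five benzyl groups may allow saturation of the flavone C2=C3 bond or hydrogenolytic opening of ring C at the benzylic C2–O1 bond, and the sulfate may hydrolyse during acidification.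

   Fallback, setting out from 19 and returning at 21:
   - the free phenol is converted with 2,2,2-trichloroethyl chlorosulfate (Et3N, DMAP, THF) into the aryl 2,2,2-trichloroethyl sulfate diester F3;
   - the five benzyl ethers are removed without hydrogen (BCl3, pentamethylbenzene, CH2Cl2, −78 °C) to give the pentaphenol trichloroethyl sulfate F4;
   - reductive cleavage of the trichloroethyl group (zinc dust, HCO2NH4, MeOH, rt) frees the sulfate, which is protonated and desalted as in step 15 to give 21.

**Further compounds**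
F1 | step 9 | (2S,3R)-enantiomer of chroman 15 | C1c2c(OCc3ccccc3)cc(OCc3ccccc3)cc2O[C@H](c2ccc(O)cc2)[C@H]1c1c(OCOC)cc(OCc2ccccc2)c2c(=O)cc(-c3ccc(OCc4ccccc4)cc3)oc12
F2 | step 11 | 4-methoxy derivative of chroman 16 (C2/C3 arrangement of 16, C4 epimers) | COC1c2c(OCc3ccccc3)cc(OCc3ccccc3)cc2O[C@@H](c2ccc(OCc3ccccc3)cc2)[C@@H]1c1c(OCOC)cc(OCc2ccccc2)c2c(=O)cc(-c3ccc(OCc4ccccc4)cc3)oc12
F3 | step 15 | flavone 7-O-(2,2,2-trichloroethoxysulfonyl) derivative of 19 | O=C1c2c(OCc3ccccc3)cc(OCc3ccccc3)cc2O[C@@H](c2ccc(OCc3ccccc3)cc2)[C@@H]1c1c(OS(=O)(=O)OCC(Cl)(Cl)Cl)cc(OCc2ccccc2)c2c(=O)cc(-c3ccc(OCc4ccccc4)cc3)oc12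
F4 | step 15 | 2,2,2-trichloroethyl ester of target sulfate 21 (all benzyl groups removed) | O=C1c2c(O)cc(O)cc2O[C@@H](c2ccc(O)cc2)[C@@H]1c1c(OS(=O)(=O)OCC(Cl)(Cl)Cl)cc(O)c2c(=O)cc(-c3ccc(O)cc3)oc12
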